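## Analysis of the target

Compound 12 is a flavanone: a chroman-4-one in which ring A is fused to the oxygen heterocycle, ring C, and a 4-hydroxyphenyl group, ring B, sits at C2. Ring A is substituted everywhere except C6, with a hydroxyl at C5 hydrogen-bonded to the C4 carbonyl, a methoxy group at C7 and a prenyl group at C8 next to the ring oxygen O1. C2 is the only stereocentre and is S; being benzylic, bound to O1 and β to the ketone, it can be lost by retro-oxa-Michael opening of ring C, which base (via the 4'-phenoxide or the C3 enolate) and strong acid both promote. The prenyl double bond is sensitive to protic and Lewis acids, electrophilic halogen, oxidants and hydrogenation, and both phenols must be masked whenever a base or an electrophile is used. The synthesis is hard for two reasons: the prenyl group must sit between the methoxy group and O1 and not at C6, and a labile stereocentre must be made late under neutral conditions. The strategy rests on the C2–H bond: in an open precursor whose O1 carries the 4-oxygenated benzyl group, the O1–CH2 hydrogens are benzylic, α to oxygen and six atoms from a carbene at C3 next to the C4 ketone. Insertion of that carbene forms C2–C3, closes ring C and sets C2 in one neutral step.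

## Retrosynthetic reasoning

**12 to 11.** The two phenolic O–H bonds are traced back to O–Si bonds in 11. Free phenols would trap a carbenoid by O–H insertion and would be deprotonated during the diazo transfer, so they stay masked until the end. Triisopropylsilyl ethers are chosen for both oxygens. At C5 the group must survive an amide base, must not migrate to the neighbouring enolate oxygen, and must shield the oxygen lone pairs from the carbenoid. Ethers with C–H bonds next to oxygen would offer a second insertion site, and esters would not survive the enolate. The forward step must free both phenols without ever forming a phenoxide.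

**11 to 10.** The C2–C3 bond is cut, which opens ring C and removes the stereocentre. This leads to diazo ketone 10, in which C2 is a prochiral O1–CH2–aryl group and C3 a diazo carbon. A cut at O1–C2 would need an asymmetric oxa-Michael closure, the reverse of the path by which C2 racemises. A cut at C4–C4a would need acid, which the prenyl group does not tolerate. The forward reaction must pick one of two enantiotopic hydrogens and must outrun attack of the carbenoid on the ether oxygen.

**10 to 8.** The C3=N2 unit is traced back to the methyl group of aryl methyl ketone 8. The methyl group is activated as its trifluoroacetyl derivative 9, which accepts the diazo group from a sulfonyl azide and then loses the activating group. This avoids building the diazo ketone from a hindered 2,6-dioxygenated aroyl electrophile.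

**8 to 4 and 7.** The O1–CH2 bond is cut to give phenol 4 and benzylic alcohol 7. Joining them by redox condensation uses the stable alcohol instead of an ionisable benzylic halide and keeps carbonate bases away from the aryl silyl ethers.

**7 to 6 to 5.** The benzylic C–O–H is traced back to the aldehyde of 6, and the O–Si bond of 6 to the phenol of 5. Silylating before reduction avoids having to tell a phenol from a benzylic alcohol.

**4 to 3.** The O–Si bond at the C6' oxygen is cut. In diol 3 this hydroxyl has only the acetyl group as neighbour, while the other lies between the acetyl group and the prenyl CH2. A bulky silyl group should go to the open one, leaving the hindered hydroxyl, the future O1, free.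

**3 to 1 and 2.** The aryl–CH2 bond of the prenyl group is cut. Because 1 is symmetric, C-alkylation by 2 can give only one mono-C-prenyl constitution, with the prenyl group between the methoxy group and a hydroxyl, as ring A requires.

## Alternatives that were turned down

**Alternative 1:** Ring C is cut at C3–C4 and O1–C2, which leads to 2-hydroxy-4-methoxy-3-(3-methylbut-2-en-1-yl)-6-(triisopropylsilyloxy)benzaldehyde A2 and 4-(triisopropylsilyloxy)styrene A3 as the two partners. In the forward sense A2 is converted in the flask into its dimethyl acetal, a chiral phosphoric acid ionises it to the 4-methoxy ortho-quinone methide, and [4+2] cycloaddition with A3 would give (2S)-2,4-cis-4,7-dimethoxy-8-prenyl-5,4'-bis(triisopropylsilyloxy)flavan A1 in one operation.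

In its favour, two bonds, ring C and the C2 centre are made in one convergent step from two simple partners, with no diazo compound. In bonds formed per step it is stronger than the chosen route.

Against it, the acid that generates the quinone methide meets in A2 a prenyl group ortho to a free phenol, an array that closes readily to a 2,2-dimethylchroman once the alkene is protonated. The product A1 also has the wrong oxidation level at C4. Hydrolysis and oxidation add two steps, and ionisation of A1 at C4 re-forms the quinone methide, from which cycloreversion can erase C2. Quinone-type oxidants would in addition attack the benzylic and allylic CH2 of the prenyl group. Finally, a stereocentre at C4 is made only to be destroyed.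

By comparison, the chosen route delivers C4 as the ketone, needs one step after the key step instead of three, and keeps acid away from the prenyl group.

**Alternative 2:** Ring C is cut at C4–C4a, which leads to (3S)-3-(4-acetoxyphenyl)-3-[5-acetoxy-3-methoxy-2-(3-methylbut-2-en-1-yl)phenoxy]propanoic acid A5 as the open precursor. Activation of A5 as its trifluoroacetic mixed anhydride would be followed by intramolecular Friedel–Crafts acylation at C4a to give (2S)-5,4'-di-O-acetyl Mundulea flavanone B A4 with ring C closed.

In its favour, the stereocentre can come from a dependable asymmetric ketone reduction, so its absolute configuration is more predictable than in a carbenoid insertion. The closure is also regiochemically forced, because C4a is the only free position ortho to O1. On both points it is stronger than the chosen route.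

Against it, the acidic acylating medium protonates or acylates the prenyl alkene, and it ionises the O1–C2 bond of A5, a benzylic ether, which causes racemisation or elimination. Assembling A5 needs etherification of a hindered ortho-prenyl phenol at a secondary benzylic carbon that leaks towards SN1. The product A4 must then lose two aryl acetates, which needs base or acid, the conditions under which ring C opens.

By comparison, the step count is similar. The chosen route offers neutral bond formation at C2 and a fluoride-labile set of protecting groups.

**Alternative 3:** Ring A is cut at C8–C8a and C4a–C5, which leads to (2S)-5-bromo-2-[4-(tert-butyldimethylsilyloxy)phenyl]-2,3-dihydro-4H-pyran-4-one A7 and the Brassard-type diene 1,3-dimethoxy-7-methyl-1-(trimethylsilyloxy)octa-1,3,6-triene A8 as partners. Diels–Alder addition of A8 across the C4a=C8a bond of A7, then loss of hydrogen bromide and of the silyl methyl ether, would aromatise ring A and give (2S)-4'-O-(tert-butyldimethylsilyl) Mundulea flavanone B A6 directly. The product A6 would need only one desilylation to reach 12.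

In its favour, C2 comes from a well-established asymmetric hetero-Diels–Alder reaction, the polarised diene fixes the ring A pattern, and the C5 hydroxyl of A6 emerges free. On reliability of enantiocontrol it is stronger than the chosen route.

Against it, the dienophile in A7 is a vinylogous ester whose C8a carries the donor O1, so it is electron-rich and sluggish even with bromine. The nucleophilic terminus of A8 carries the prenyl group, so the C8–C8a bond joins two crowded centres. Forcing thermal conditions and the elimination step expose C2 to β-elimination of O1, and A8 needs about three steps of its own.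

By comparison, the chosen route starts from an intact ring A, settles regiochemistry by simple phenol chemistry, and confines the risk to one intramolecular, neutral step.

Key step: step 7

Remark on the chemistry: The enantiomer of Rh2(PTTL)4 that induces the (2S) configuration in the insertion is assigned by the first run. Either form of the catalyst is available from the corresponding tert-leucine.

## Route

**Step 1**
Reactants: 1 2',6'-dihydroxy-4'-methoxyacetophenone; 2 prenyl bromide (1-bromo-3-methylbut-2-ene)
Product: 3 1-[2,6-dihydroxy-4-methoxy-3-(3-methylbut-2-en-1-yl)phenyl]ethanone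
Conditions: 2 (1.0 equiv), KOH (10% aq), 0 °C → rt
Reagents that add atoms: none
Why: Nuclear C-prenylation of a phenoxide: in water the oxygen atoms are solvated and the ambident anion of 1 attacks the primary allylic bromide through carbon (SN2). C3 and C5 of 1 are equivalent, so only one mono-C-prenyl constitution can form. A modest conversion is expected because O-alkylation and double alkylation compete, and unchanged 1 is recovered.

**Step 2**
Reactants: 3 1-[2,6-dihydroxy-4-methoxy-3-(3-methylbut-2-en-1-yl)phenyl]ethanone
Product: 4 1-[2-hydroxy-4-methoxy-3-(3-methylbut-2-en-1-yl)-6-(triisopropylsilyloxy)phenyl]ethanone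
Conditions: TIPSCl (1.05 equiv), imidazole, DMF, 0 °C → rt
Reagents that add atoms: triisopropylsilyl chloride, CC(C)[Si](Cl)(C(C)C)C(C)C
Why: Imidazole-promoted silylation of a phenol, selective on steric grounds: the C6 hydroxyl has only the acetyl group as neighbour, whereas the C2 hydroxyl lies between the acetyl group and the prenyl CH2. Once one oxygen is silylated the other is locked in the hydrogen bond to the carbonyl and should not react further.

**Step 3**
Reactants: 5 4-hydroxybenzaldehyde
Product: 6 4-(triisopropylsilyloxy)benzaldehyde
Conditions: TIPSCl, imidazole, DMF, rt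
Reagents that add atoms: triisopropylsilyl chloride, CC(C)[Si](Cl)(C(C)C)C(C)C
Why: Standard silyl ether formation at an acidic, unhindered phenol; the aldehyde is inert to the silyl chloride and imidazole.

**Step 4**
Reactants: 6 4-(triisopropylsilyloxy)benzaldehyde
Product: 7 [4-(triisopropylsilyloxy)phenyl]methanol
Conditions: NaBH4, MeOH/THF, 0 °C
Reagents that add atoms: none
Why: Borohydride reduction of an aromatic aldehyde to the benzylic alcohol; the aryl triisopropylsilyl ether withstands brief exposure to cold methanolic borohydride.

**Step 5**
Reactants: 4 1-[2-hydroxy-4-methoxy-3-(3-methylbut-2-en-1-yl)-6-(triisopropylsilyloxy)phenyl]ethanone; 7 [4-(triisopropylsilyloxy)phenyl]methanol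
Product: 8 1-[4-methoxy-3-(3-methylbut-2-en-1-yl)-6-(triisopropylsilyloxy)-2-{[4-(triisopropylsilyloxy)phenyl]methoxy}phenyl]ethanone
Conditions: PPh3, DIAD, THF, 0 °C → rt
Reagents that add atoms: none
Why: Mitsunobu etherification: the acidic ortho-acyl phenol 4 is alkylated at oxygen by the alkoxyphosphonium ion of the primary benzylic alcohol 7. The medium is neutral, so the aryl silyl ethers see no carbonate base and no benzylic halide has to be handled.

**Step 6**
Reactants: 8 1-[4-methoxy-3-(3-methylbut-2-en-1-yl)-6-(triisopropylsilyloxy)-2-{[4-(triisopropylsilyloxy)phenyl]methoxy}phenyl]ethanone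
Product: 10 2-diazo-1-[4-methoxy-3-(3-methylbut-2-en-1-yl)-6-(triisopropylsilyloxy)-2-{[4-(triisopropylsilyloxy)phenyl]methoxy}phenyl]ethanone, via trifluoroacetyl ketone 9 (not isolated)
Conditions: LiN(SiMe3)2, THF, −78 °C; CF3CO2CH2CF3, −78 °C, 5% aq HCl work-up; then MsN3, Et3N, H2O (1 equiv), MeCN, rt
Reagents that add atoms: 2,2,2-trifluoroethyl trifluoroacetate, O=C(OCC(F)(F)F)C(F)(F)F (trifluoroacetyl group of 9); methanesulfonyl azide, CS(=O)(=O)N=[N+]=[N-] (diazo nitrogen atoms of 10)
Why: Detrifluoroacetylative diazo transfer: the kinetic lithium enolate of the methyl ketone is C-acylated to the 1,3-diketone 9, which accepts the diazo group from the sulfonyl azide and then loses the trifluoroacetyl group to the sulfonamide nitrogen. The low temperature and the bulk of the triisopropylsilyl group should hold the neighbouring silyl ether in place, and the amine and water of the second stage do not affect aryl triisopropylsilyl ethers.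

**Step 7**
Reactants: 10 2-diazo-1-[4-methoxy-3-(3-methylbut-2-en-1-yl)-6-(triisopropylsilyloxy)-2-{[4-(triisopropylsilyloxy)phenyl]methoxy}phenyl]ethanone
Product: 11 (2S)-7-methoxy-8-(3-methylbut-2-en-1-yl)-5-(triisopropylsilyloxy)-2-[4-(triisopropylsilyloxy)phenyl]chroman-4-one
Conditions: Rh2(PTTL)4 (dirhodium tetrakis[N-phthaloyl-tert-leucinate], 2 mol %, enantiomer chosen for the (2S) configuration of 11), CH2Cl2, 4 Å molecular sieves, 0 °C, slow addition of 10
Reagents that add atoms: none
Why: Rh2(PTTL)4, a paddlewheel of two divalent rhodium centres, is attacked by the diazo carbon of 10 and, after loss of nitrogen, carries an electrophilic carbenoid at C3. The carbenoid takes one of the two hydrogens of the O1–CH2–aryl group in a concerted, asynchronous three-centre transition state with hydride-transfer character, forms C2–C3 and releases the catalyst. The closest known reaction type is the chiral dirhodium carboxylate-catalysed intramolecular C–H insertion of ortho-alkoxyaryl diazomethyl ketones to chroman-4-ones. Ring C is closed as a six-membered ring by 1,6-insertion through the array C3–C4–C4a–C8a–O1–C2, with ring A as the rigid tether. C2 is set under catalyst control: the N-phthaloyl-tert-leucinate ligands differentiate the two enantiotopic benzylic hydrogens, there being no other stereocentre in 10. The step needs chemoselectivity for C–H insertion over ylide formation at O1 or at the C5 oxygen and over reaction with the prenyl double bond: the C–H bond is made hydridic by the O1 lone pair and the 4-silyloxyphenyl ring, O1 is a weakly basic aryl ether oxygen flanked by two ortho substituents, the C5 oxygen is buried under the triisopropylsilyl group, and the alkene cannot reach C3 without a meta-bridged ring, while slow addition suppresses intermolecular cyclopropanation and carbene dimerisation. The neutral, aprotic medium leaves the new C2 centre untouched.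

**Step 8**
Reactants: 11 (2S)-7-methoxy-8-(3-methylbut-2-en-1-yl)-5-(triisopropylsilyloxy)-2-[4-(triisopropylsilyloxy)phenyl]chroman-4-one
Product: 12 (2S)-5-hydroxy-2-(4-hydroxyphenyl)-7-methoxy-8-(3-methylbut-2-en-1-yl)chroman-4-one (Mundulea flavanone B)
Conditions: Bu4NF, AcOH (1:1), THF, 0 °C → rt
Reagents that add atoms: none
Why: Fluoride-mediated cleavage of both aryl silyl ethers, driven by Si–F bond formation. The acetic acid buffer protonates each phenoxide as it forms, so neither the 4'-phenoxide nor a C3 enolate can open ring C by retro-oxa-Michael reaction, and C2 should be retained; the prenyl group is inert.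

## Compound list

1 | 2',6'-dihydroxy-4'-methoxyacetophenone | COc1cc(O)c(C(C)=O)c(O)c1 | starting material
2 | prenyl bromide (1-bromo-3-methylbut-2-ene) | CC(C)=CCBr | starting material
3 | 1-[2,6-dihydroxy-4-methoxy-3-(3-methylbut-2-en-1-yl)phenyl]ethanone | COc1cc(O)c(C(C)=O)c(O)c1CC=C(C)C | intermediate
4 | 1-[2-hydroxy-4-methoxy-3-(3-methylbut-2-en-1-yl)-6-(triisopropylsilyloxy)phenyl]ethanone | COc1cc(O[Si](C(C)C)(C(C)C)C(C)C)c(C(C)=O)c(O)c1CC=C(C)C | intermediate
5 | 4-hydroxybenzaldehyde | O=Cc1ccc(O)cc1 | starting material
6 | 4-(triisopropylsilyloxy)benzaldehyde | O=Cc1ccc(O[Si](C(C)C)(C(C)C)C(C)C)cc1 | intermediate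
7 | [4-(triisopropylsilyloxy)phenyl]methanol | OCc1ccc(O[Si](C(C)C)(C(C)C)C(C)C)cc1 | intermediate
8 | 1-[4-methoxy-3-(3-methylbut-2-en-1-yl)-6-(triisopropylsilyloxy)-2-{[4-(triisopropylsilyloxy)phenyl]methoxy}phenyl]ethanone | COc1cc(O[Si](C(C)C)(C(C)C)C(C)C)c(C(C)=O)c(OCc2ccc(O[Si](C(C)C)(C(C)C)C(C)C)cc2)c1CC=C(C)C | intermediate
9 | 4,4,4-trifluoro-1-[4-methoxy-3-(3-methylbut-2-en-1-yl)-6-(triisopropylsilyloxy)-2-{[4-(triisopropylsilyloxy)phenyl]methoxy}phenyl]butane-1,3-dione | COc1cc(O[Si](C(C)C)(C(C)C)C(C)C)c(C(=O)CC(=O)C(F)(F)F)c(OCc2ccc(O[Si](C(C)C)(C(C)C)C(C)C)cc2)c1CC=C(C)C | intermediate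
10 | 2-diazo-1-[4-methoxy-3-(3-methylbut-2-en-1-yl)-6-(triisopropylsilyloxy)-2-{[4-(triisopropylsilyloxy)phenyl]methoxy}phenyl]ethanone | COc1cc(O[Si](C(C)C)(C(C)C)C(C)C)c(C(=O)C=[N+]=[N-])c(OCc2ccc(O[Si](C(C)C)(C(C)C)C(C)C)cc2)c1CC=C(C)C | intermediate
11 | (2S)-7-methoxy-8-(3-methylbut-2-en-1-yl)-5-(triisopropylsilyloxy)-2-[4-(triisopropylsilyloxy)phenyl]chroman-4-one | COc1cc(O[Si](C(C)C)(C(C)C)C(C)C)c2c(c1CC=C(C)C)O[C@H](c1ccc(O[Si](C(C)C)(C(C)C)C(C)C)cc1)CC2=O | intermediate
12 | (2S)-5-hydroxy-2-(4-hydroxyphenyl)-7-methoxy-8-(3-methylbut-2-en-1-yl)chroman-4-one (Mundulea flavanone B) | COc1cc(O)c2c(c1CC=C(C)C)O[C@H](c1ccc(O)cc1)CC2=O | target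

## Step count and risks

Total step count: 8. Longest linear sequence: 6 steps (1 → 3 → 4 → 8 → 10 → 11 → 12; the branch from 5 through 6 and 7 is equally long).

**Step 7 (key step).** The carbenoid may attack the lone pair of O1 instead of the C–H bond, forming a five-membered oxonium ylide that rearranges by 1,2-shift of the benzyl group. Enantioselectivity may also erode if the very electrophilic acceptor-only carbenoid abstracts hydride first, since the resulting ion pair can close from either face. The absolute sense of induction must be established as well.

Fallback: C2 is created instead by enantioselective conjugate arylation of a chromone; the detour sets out from 4 and comes back to the route at 12. Condensation of 4 with N,N-dimethylformamide dimethyl acetal (toluene, 90 °C) should give (E)-3-(dimethylamino)-1-[2-hydroxy-4-methoxy-3-(3-methylbut-2-en-1-yl)-6-(triisopropylsilyloxy)phenyl]prop-2-en-1-one F1 with loss of methanol. Mild acid (pyridinium 4-toluenesulfonate, toluene, 60 °C) should then cyclise F1 with loss of dimethylamine to 7-methoxy-8-(3-methylbut-2-en-1-yl)-5-(triisopropylsilyloxy)-4H-chromen-4-one F2 as the conjugate acceptor. Commercial 4-(tert-butyldimethylsilyloxy)phenylboronic acid is then added to F2 under Pd(OCOCF3)2 and the enantiomer of the tert-butyl pyridine-oxazoline ligand that leads to the (2S) series (NH4PF6, water, 1,2-dichloroethane, 60 °C). This should give (2S)-2-[4-(tert-butyldimethylsilyloxy)phenyl]-7-methoxy-8-(3-methylbut-2-en-1-yl)-5-(triisopropylsilyloxy)chroman-4-one F3 by a known palladium-catalysed asymmetric 1,4-addition to chromones. Desilylation of F3 under the conditions of step 8 then leads to 12.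

**Step 1.** Alkylation of the ambident phenoxide at oxygen and a second alkylation can drain material, so conversion to the mono-C-prenyl product may be low.

Fallback: the prenyl group is delivered through oxygen and then moved to carbon; the detour sets out from 1 and comes back to the route at 3. O-alkylation of one hydroxyl of 1 with 2 (K2CO3, acetone, reflux) should give 1-[2-hydroxy-4-methoxy-6-(3-methylbut-2-en-1-yloxy)phenyl]ethanone F4 as the mono-ether, because the second hydroxyl stays chelated to the carbonyl. Heating F4 in N,N-diethylaniline at 190 °C should then trigger a para-Claisen–Cope sequence that moves the prenyl group to the carbon para to the ether oxygen, the one between the methoxy group and the other hydroxyl, which is 3.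

**Step 2.** Silylation may occur at the hindered hydroxyl or at both if the steric difference between the two chelated phenols is too small.

Fallback: the benzylic ether is fixed before the prenyl group, so that no choice between two hydroxyls is needed; the detour sets out from 1 and comes back to the route at 8. Mitsunobu etherification of one hydroxyl of the symmetric diol 1 with 7 (PPh3, DIAD, THF) should give 1-[2-hydroxy-4-methoxy-6-{[4-(triisopropylsilyloxy)phenyl]methoxy}phenyl]ethanone F5 as the only mono-ether. O-prenylation of the remaining hydroxyl of F5 with 2 (K2CO3, DMF, rt) should give 1-[4-methoxy-2-(3-methylbut-2-en-1-yloxy)-6-{[4-(triisopropylsilyloxy)phenyl]methoxy}phenyl]ethanone F6 as the bis-ether. F6 is then warmed with Eu(fod)3 (tris(6,6,7,7,8,8,8-heptafluoro-2,2-dimethyl-3,5-octanedionato)europium; CHCl3, 60 °C). This para-Claisen–Cope rearrangement should move the prenyl group to the carbon para to its oxygen, between the methoxy and benzyloxy groups, and give 1-[6-hydroxy-4-methoxy-3-(3-methylbut-2-en-1-yl)-2-{[4-(triisopropylsilyloxy)phenyl]methoxy}phenyl]ethanone F7 with one free hydroxyl. Silylation of that hydroxyl in F7 (TIPSCl, imidazole, DMF) leads to 8.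

**Step 6.** The silyl group may migrate from the C6 oxygen to the neighbouring enolate oxygen, or C-acylation of the hindered enolate may be incomplete, leaving the diazo transfer without an activated substrate.

Fallback: the methyl ketone is activated without a metal enolate; the detour sets out from 8 and comes back to the route at 10. Heating 8 with N,N-dimethylformamide dimethyl acetal (neat, 110 °C) should give (E)-3-(dimethylamino)-1-[4-methoxy-3-(3-methylbut-2-en-1-yl)-6-(triisopropylsilyloxy)-2-{[4-(triisopropylsilyloxy)phenyl]methoxy}phenyl]prop-2-en-1-one F8 with loss of methanol. 4-Methylbenzenesulfonyl azide (MeCN, rt) should then add to the enamine double bond of F8 and the adduct should fragment to 10 together with the N-sulfonyl formamidine.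

## Further compounds

F1 | step 7 | (E)-3-(dimethylamino)-1-[2-hydroxy-4-methoxy-3-(3-methylbut-2-en-1-yl)-6-(triisopropylsilyloxy)phenyl]prop-2-en-1-one | COc1cc(O[Si](C(C)C)(C(C)C)C(C)C)c(C(=O)/C=C/N(C)C)c(O)c1CC=C(C)C
F2 | step 7 | 7-methoxy-8-(3-methylbut-2-en-1-yl)-5-(triisopropylsilyloxy)-4H-chromen-4-one | COc1cc(O[Si](C(C)C)(C(C)C)C(C)C)c2c(c1CC=C(C)C)OC=CC2=O
F3 | step 7 | (2S)-2-[4-(tert-butyldimethylsilyloxy)phenyl]-7-methoxy-8-(3-methylbut-2-en-1-yl)-5-(triisopropylsilyloxy)chroman-4-one | COc1cc(O[Si](C(C)C)(C(C)C)C(C)C)c2c(c1CC=C(C)C)O[C@H](c1ccc(O[Si](C)(C)C(C)(C)C)cc1)CC2=O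
F4 | step 1 | 1-[2-hydroxy-4-methoxy-6-(3-methylbut-2-en-1-yloxy)phenyl]ethanone | COc1cc(O)c(C(C)=O)c(OCC=C(C)C)c1
F5 | step 2 | 1-[2-hydroxy-4-methoxy-6-{[4-(triisopropylsilyloxy)phenyl]methoxy}phenyl]ethanone | COc1cc(O)c(C(C)=O)c(OCc2ccc(O[Si](C(C)C)(C(C)C)C(C)C)cc2)c1
F6 | step 2 | 1-[4-methoxy-2-(3-methylbut-2-en-1-yloxy)-6-{[4-(triisopropylsilyloxy)phenyl]methoxy}phenyl]ethanone | COc1cc(OCC=C(C)C)c(C(C)=O)c(OCc2ccc(O[Si](C(C)C)(C(C)C)C(C)C)cc2)c1
F7 | step 2 | 1-[6-hydroxy-4-methoxy-3-(3-methylbut-2-en-1-yl)-2-{[4-(triisopropylsilyloxy)phenyl]methoxy}phenyl]ethanone | COc1cc(O)c(C(C)=O)c(OCc2ccc(O[Si](C(C)C)(C(C)C)C(C)C)cc2)c1CC=C(C)C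
F8 | step 6 | (E)-3-(dimethylamino)-1-[4-methoxy-3-(3-methylbut-2-en-1-yl)-6-(triisopropylsilyloxy)-2-{[4-(triisopropylsilyloxy)phenyl]methoxy}phenyl]prop-2-en-1-one | COc1cc(O[Si](C(C)C)(C(C)C)C(C)C)c(C(=O)/C=C/N(C)C)c(OCc2ccc(O[Si](C(C)C)(C(C)C)C(C)C)cc2)c1CC=C(C)C
A1 | alternative 1 | (2S)-2,4-cis-4,7-dimethoxy-8-prenyl-5,4'-bis(triisopropylsilyloxy)flavan | COc1cc(O[Si](C(C)C)(C(C)C)C(C)C)c2c(c1CC=C(C)C)O[C@H](c1ccc(O[Si](C(C)C)(C(C)C)C(C)C)cc1)C[C@@H]2OC
A2 | alternative 1 | 2-hydroxy-4-methoxy-3-(3-methylbut-2-en-1-yl)-6-(triisopropylsilyloxy)benzaldehyde | COc1cc(O[Si](C(C)C)(C(C)C)C(C)C)c(C=O)c(O)c1CC=C(C)C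
A3 | alternative 1 | 4-(triisopropylsilyloxy)styrene | C=Cc1ccc(O[Si](C(C)C)(C(C)C)C(C)C)cc1
A4 | alternative 2 | (2S)-5,4'-di-O-acetyl Mundulea flavanone B | CC(=O)Oc1cc(OC)c(CC=C(C)C)c2c1C(=O)C[C@@H](c1ccc(OC(C)=O)cc1)O2
A5 | alternative 2 | (3S)-3-(4-acetoxyphenyl)-3-[5-acetoxy-3-methoxy-2-(3-methylbut-2-en-1-yl)phenoxy]propanoic acid | CC(=O)Oc1cc(OC)c(CC=C(C)C)c(O[C@@H](CC(=O)O)c2ccc(OC(C)=O)cc2)c1
A6 | alternative 3 | (2S)-4'-O-(tert-butyldimethylsilyl) Mundulea flavanone B | COc1cc(O)c2c(c1CC=C(C)C)O[C@H](c1ccc(O[Si](C)(C)C(C)(C)C)cc1)CC2=O
A7 | alternative 3 | (2S)-5-bromo-2-[4-(tert-butyldimethylsilyloxy)phenyl]-2,3-dihydro-4H-pyran-4-one | O=C1C[C@@H](c2ccc(O[Si](C)(C)C(C)(C)C)cc2)OC=C1Br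
A8 | alternative 3 | 1,3-dimethoxy-7-methyl-1-(trimethylsilyloxy)octa-1,3,6-triene | COC(O[Si](C)(C)C)=CC(OC)=CCC=C(C)C
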